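**Retrosynthetic overview**
- 17 ⇐ 16 ⇐ 14. The acrylic acid is installed last. Its α-carbon travels through the route as a carbonyl carbon (imide → Weinreb amide → methyl ketone → enol triflate → Pd hydroxycarbonylation).
- Key disconnection: C2–C3 and C4=C5 of the dihydropyran are cut together. This removes C3–C4 as vinyltriphenylphosphonium bromide 8 and leaves the acyclic keto imide 7. The only ring and the only stereocentre are formed in this step.
- Enabling feature: in the 3,6-dihydro-2H-pyran ring, C2 lies between O1 and the acrylate α-carbon, and the side-chain-bearing olefin carbon C5 is joined to it through C2–O1–C6–C5. C2 can therefore be a glycolate enolate carbon and C5 a ketone carbon. The missing CH2–CH= unit is what such a nucleophile/carbonyl pair takes up from a vinylphosphonium salt.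
- 7 ⇐ keto acid 4 + auxiliary 5. 4 ⇐ retro-Claisen opening of the symmetrical dione 3 ⇐ 1 + 2. The C–C–O–C–C chain of 1 becomes Cα–C2–O1–C6–C5.

Key step: step 4

Remark: ring atoms are named by pyran numbering (O1, C2 to C6). Compounds 1, 2 (as the 2E,6E isomer), 5 and 8 are taken as commercial.

**Step 1**
Reactants: 1 2H-pyran-3,5(4H,6H)-dione; 2 (2E,6E)-farnesyl bromide
Product: 3 4-[(2E,6E)-3,7,11-trimethyldodeca-2,6,10-trien-1-yl]-2H-pyran-3,5(4H,6H)-dione
Conditions: 1 (1.5 equiv), KOH (1.5 equiv), H2O/MeOH, 0 °C → rt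
Reagents that add atoms: none
Why: C-alkylation of a cyclic 1,3-dione enolate with an allylic bromide (SN2) should go to C4 because the protic medium solvates the enolate oxygens and the electrophile is soft; the excess of the symmetrical dione holds back dialkylation, and the olefin geometry of 2 is not touched.

**Step 2**
Reactants: 3 4-farnesyl-2H-pyran-3,5(4H,6H)-dione
Product: 4 2-{[(5E,9E)-6,10,14-trimethyl-2-oxopentadeca-5,9,13-trien-1-yl]oxy}acetic acid
Conditions: NaOH (5 equiv), H2O/EtOH, reflux; then HCl to pH 2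
Reagents that add atoms: sodium hydroxide [Na+].[OH-]
Why: Retro-Claisen reaction (alkaline acid cleavage of a 2-alkyl-1,3-dione): hydroxide adds to one of the two equivalent carbonyl groups and C–C cleavage is made irreversible by carboxylate formation, so the symmetry of 3 allows only one keto acid.

**Step 3**
Reactants: 4 keto acid; 5 (S)-4-benzyloxazolidin-2-one
Product: 7 (S)-4-benzyl-3-(2-{[(5E,9E)-6,10,14-trimethyl-2-oxopentadeca-5,9,13-trien-1-yl]oxy}acetyl)oxazolidin-2-one, via mixed pivalic anhydride 6 (not isolated)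
Conditions: PivCl, Et3N, THF, −20 °C; then LiCl, 5, −20 °C → rt
Reagents that add atoms: pivaloyl chloride CC(C)(C)C(=O)Cl (its acyl group is carried by 6 only and is lost again on the way to 7)
Why: Mixed-anhydride N-acylation of an oxazolidinone under Et3N/LiCl needs no strong base, so the ketone should survive; the hindered pivaloyl carbonyl directs attack to the glycolyl carbonyl, and the stereocentre of 5 is untouched.

**Step 4**
Reactants: 7 keto imide; 8 vinyltriphenylphosphonium bromide
Product: 11 (S)-4-benzyl-3-{(R)-5-[(3E,7E)-4,8,12-trimethyltrideca-3,7,11-trien-1-yl]-3,6-dihydro-2H-pyran-2-carbonyl}oxazolidin-2-one, via sodium Z-enolate 9 (not isolated), via phosphonium ylide 10 (not isolated)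
Conditions: NaHMDS (1.05 equiv), THF, −78 °C; 8 (1.2 equiv, in CH2Cl2), −78 → −40 °C; then → rt
Reagents that add atoms: sodium bis(trimethylsilyl)amide C[Si](C)(C)[N-][Si](C)(C)C.[Na+] (only the Na+ of 9)
Why: Proposed new method: NaHMDS should take the most acidic proton of 7 (the OCH2 group next to the imide) to give the sodium-chelated Z-enolate 9, which adds through C2 to the CH2 terminus of the cationic acceptor 8 (C2–C3 bond) and thereby sets free the non-stabilised ylide 10, whose carbanion C4 attacks the ketone carbon C5 and, after oxaphosphetane collapse, leaves the C4=C5 bond and Ph3PO. The closest known reaction type is the Michael addition/intramolecular Wittig annulation of vinyltriphenylphosphonium bromide (Schweizer's reagent) with keto-substituted malonate and β-keto ester anions, which gives cyclopentenes and cyclohexenes; what is new is a singly activated, auxiliary-bound glycolate enolate as the donor. The dihydropyran closes by 6-exo-trig attack of the ylide carbon on the C=O group, and because both olefin carbons end up in the six-membered ring the double bond can only be endocyclic, cis within the ring and located at C4=C5. The new stereocentre C2 is controlled by the benzyl group of the (S)-auxiliary, which shields one face of the planar chelated enolate in the same sense as in allyl halide alkylations of glycolyl oxazolidinones, so that the new CH2 group should enter to give (R). The step needs site-selective enolisation and no acyl transfer: the imide CH2 is the most acidic C–H position, HMDS-type bases discriminate on acidity, −78 °C holds back Dieckmann-type attack of any ketone enolate on the imide, and the cation–anion pairing of 8 with 9 should make C–C bond formation fast. No base stronger than the ylide remains after the addition and the α-branched imide 11 is shielded from deprotonation by A(1,3) strain, so C2 should not epimerise.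

**Step 5**
Reactants: 11 dihydropyranyl imide
Product: 12 (R)-N-methoxy-N-methyl-5-[(3E,7E)-4,8,12-trimethyltrideca-3,7,11-trien-1-yl]-3,6-dihydro-2H-pyran-2-carboxamide
Conditions: MeONHMe·HCl (3 equiv), AlMe3 (3 equiv), CH2Cl2, −10 °C → rt; 1 M HCl work-up
Reagents that add atoms: N,O-dimethylhydroxylamine hydrochloride CNOC.Cl
Why: Aluminium amide transamidation of an N-acyl oxazolidinone to the Weinreb amide attacks the exocyclic carbonyl group and is not basic, so C2 should keep its configuration and the auxiliary should be recovered.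

**Step 6**
Reactants: 12 Weinreb amide
Product: 14 1-{(R)-5-[(3E,7E)-4,8,12-trimethyltrideca-3,7,11-trien-1-yl]-3,6-dihydro-2H-pyran-2-yl}ethan-1-one, via magnesium hemiaminal chelate 13 (not isolated)
Conditions: MeMgBr (1.5 equiv), THF, −20 → 0 °C; cold 1 M HCl
Reagents that add atoms: methylmagnesium bromide C[Mg]Br
Why: Weinreb ketone synthesis: the chelated tetrahedral adduct 13 persists until the cold acidic quench, which should prevent over-addition and leave no base in contact with the α-alkoxy ketone.

**Step 7**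
Reactants: 14 methyl ketone
Product: 16 1-{(R)-5-[(3E,7E)-4,8,12-trimethyltrideca-3,7,11-trien-1-yl]-3,6-dihydro-2H-pyran-2-yl}ethenyl trifluoromethanesulfonate, via potassium enolate 15 (not isolated)
Conditions: KHMDS (1.1 equiv), THF, −78 °C; Comins' reagent, −78 → −40 °C; NH4Cl quench
Reagents that add atoms: Comins' reagent O=S(=O)(N(c1ccc(Cl)cn1)S(=O)(=O)C(F)(F)F)C(F)(F)F; potassium bis(trimethylsilyl)amide C[Si](C)(C)[N-][Si](C)(C)C.[K+] (only the K+ of 15)
Why: Kinetic enolate formation followed by O-triflation: the bulky base should remove a proton of the unhindered CH3 group at −78 °C rather than the tertiary C2–H, so the terminal enol triflate forms and C2 is not touched.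

**Step 8**
Reactants: 16 enol triflate
Product: 17 (R)-2-{5-[(3E,7E)-4,8,12-trimethyltrideca-3,7,11-trien-1-yl]-3,6-dihydro-2H-pyran-2-yl}prop-2-enoic acid (target)
Conditions: Pd(OAc)2 (5 mol%), dppf (6 mol%), CO (1 atm), H2O, Et3N, DMF, 50 °C; KHSO4 work-up
Reagents that add atoms: carbon monoxide [C-]#[O+]; water O
Why: Palladium-catalysed hydroxycarbonylation of an enol triflate (oxidative addition, CO insertion, hydrolysis of the acyl-palladium species) turns C–OTf into C–CO2H with the methylidene group already in place and should leave C2, the ring olefin and the trisubstituted chain olefins untouched.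

**Compound list**
1 | 2H-pyran-3,5(4H,6H)-dione | O=C1COCC(=O)C1 | starting material
2 | (2E,6E)-farnesyl bromide, (2E,6E)-1-bromo-3,7,11-trimethyldodeca-2,6,10-triene | CC(C)=CCC/C(C)=C/CC/C(C)=C/CBr | starting material
3 | 4-[(2E,6E)-3,7,11-trimethyldodeca-2,6,10-trien-1-yl]-2H-pyran-3,5(4H,6H)-dione | O=C1COCC(=O)C1C/C=C(\C)CC/C=C(\C)CCC=C(C)C | intermediate
4 | 2-{[(5E,9E)-6,10,14-trimethyl-2-oxopentadeca-5,9,13-trien-1-yl]oxy}acetic acid | OC(=O)COCC(=O)CC/C=C(\C)CC/C=C(\C)CCC=C(C)C | intermediate
5 | (S)-4-benzyloxazolidin-2-one | O=C1N[C@@H](Cc2ccccc2)CO1 | starting material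
6 | mixed anhydride of 4 and pivalic acid | CC(C)(C)C(=O)OC(=O)COCC(=O)CC/C=C(\C)CC/C=C(\C)CCC=C(C)C | intermediate
7 | (S)-4-benzyl-3-(2-{[(5E,9E)-6,10,14-trimethyl-2-oxopentadeca-5,9,13-trien-1-yl]oxy}acetyl)oxazolidin-2-one | O=C(COCC(=O)CC/C=C(\C)CC/C=C(\C)CCC=C(C)C)N1[C@@H](Cc2ccccc2)COC1=O | intermediate
8 | vinyltriphenylphosphonium bromide | C=C[P+](c1ccccc1)(c1ccccc1)c1ccccc1.[Br-] | starting material
9 | sodium (Z)-enolate of 7 | [Na+].[O-]/C(=C\OCC(=O)CC/C=C(\C)CC/C=C(\C)CCC=C(C)C)N1[C@@H](Cc2ccccc2)COC1=O | intermediate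
10 | ylide: (S)-4-benzyl-3-[(R)-2-{[(5E,9E)-6,10,14-trimethyl-2-oxopentadeca-5,9,13-trien-1-yl]oxy}-4-(triphenyl-λ5-phosphanylidene)butanoyl]oxazolidin-2-one | O=C(CC/C=C(\C)CC/C=C(\C)CCC=C(C)C)CO[C@H](CC=P(c1ccccc1)(c1ccccc1)c1ccccc1)C(=O)N1[C@@H](Cc2ccccc2)COC1=O | intermediate
11 | (S)-4-benzyl-3-{(R)-5-[(3E,7E)-4,8,12-trimethyltrideca-3,7,11-trien-1-yl]-3,6-dihydro-2H-pyran-2-carbonyl}oxazolidin-2-one | O=C([C@H]1CC=C(CC/C=C(\C)CC/C=C(\C)CCC=C(C)C)CO1)N1[C@@H](Cc2ccccc2)COC1=O | intermediate
12 | (R)-N-methoxy-N-methyl-5-[(3E,7E)-4,8,12-trimethyltrideca-3,7,11-trien-1-yl]-3,6-dihydro-2H-pyran-2-carboxamide | CON(C)C(=O)[C@H]1CC=C(CC/C=C(\C)CC/C=C(\C)CCC=C(C)C)CO1 | intermediate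
13 | bromomagnesium alkoxide of the tetrahedral MeMgBr adduct of 12 (hemiaminal carbon not defined) | CC(O[Mg]Br)(N(C)OC)[C@H]1CC=C(CC/C=C(\C)CC/C=C(\C)CCC=C(C)C)CO1 | intermediate
14 | 1-{(R)-5-[(3E,7E)-4,8,12-trimethyltrideca-3,7,11-trien-1-yl]-3,6-dihydro-2H-pyran-2-yl}ethan-1-one | CC(=O)[C@H]1CC=C(CC/C=C(\C)CC/C=C(\C)CCC=C(C)C)CO1 | intermediate
15 | potassium enolate of 14 (terminal) | [K+].[O-]C(=C)[C@H]1CC=C(CC/C=C(\C)CC/C=C(\C)CCC=C(C)C)CO1 | intermediate
16 | 1-{(R)-5-[(3E,7E)-4,8,12-trimethyltrideca-3,7,11-trien-1-yl]-3,6-dihydro-2H-pyran-2-yl}ethenyl trifluoromethanesulfonate | C=C(OS(=O)(=O)C(F)(F)F)[C@H]1CC=C(CC/C=C(\C)CC/C=C(\C)CCC=C(C)C)CO1 | intermediate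
17 | (R)-2-{5-[(3E,7E)-4,8,12-trimethyltrideca-3,7,11-trien-1-yl]-3,6-dihydro-2H-pyran-2-yl}prop-2-enoic acid | C=C(C(=O)O)[C@H]1CC=C(CC/C=C(\C)CC/C=C(\C)CCC=C(C)C)CO1 | target

Total step count: 8
Longest linear sequence: 8 steps (1 or 2 → 17)

**Steps most likely to fail**

1. Step 4.
- What may go wrong: enolisation may take place in part on the ketone side, followed by Dieckmann-type acyl transfer with loss of the auxiliary. The Michael addition may be too slow at the temperatures the glycolate enolate tolerates. Facial selectivity toward a cationic acceptor may be lower than toward allyl halides.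
- Fallback (known chemistry): it sets out from 4 and comes back at 11. Wittig methylenation of the ketone (Ph3P=CH2, excess, THF) would give the methylidene acid F1. Acylation of 5 as in step 3 would give the methylidene imide F2. NaHMDS and allyl iodide (auxiliary-controlled glycolate alkylation) would give the (R)-allylated imide F3. Ring-closing metathesis (Grubbs II, CH2Cl2, reflux) between the monosubstituted and the 1,1-disubstituted olefin would then close the dihydropyran to 11.

2. Step 7.
- What may go wrong: deprotonation at C2 instead of at the methyl group would lead to the internal enol triflate and to racemisation.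
- Fallback: it avoids any enolate next to C2, sets out from 12 and comes back at 17. DIBAL-H reduction would give the pyran-2-carbaldehyde F4. Ohira–Bestmann homologation (K2CO3, MeOH) would give the 2-ethynyl dihydropyran F5. Palladium-catalysed Markovnikov hydroxycarbonylation of the terminal alkyne (Pd(OAc)2, 2-pyridyldiphenylphosphine, catalytic MsOH, CO, H2O) would give 17.

3. Step 2.
- What may go wrong: the fully enolised dione may resist attack by hydroxide, and the α-alkoxy ketone may undergo aldol self-condensation during long heating in alkali.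
- Fallback: it builds the ether bond instead of opening a ring, sets out from 2 and comes back at 4. Acetoacetic ester alkylation (ethyl acetoacetate, NaOEt) would give the farnesylated acetoacetate F6. Saponification and decarboxylation would give (5E,9E)-farnesylacetone F7. Kinetic enolisation (LDA, −78 °C) and oxidation with a Davis oxaziridine would give the hydroxymethyl ketone F8. Rh2(OAc)4-catalysed O–H insertion with ethyl diazoacetate would give the ethyl ester F9. LiOH hydrolysis would give 4.

**Further compounds**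
F1 | step 4 | 2-{[(5E,9E)-6,10,14-trimethyl-2-methylidenepentadeca-5,9,13-trien-1-yl]oxy}acetic acid | C=C(CC/C=C(\C)CC/C=C(\C)CCC=C(C)C)COCC(=O)O
F2 | step 4 | (S)-4-benzyl-3-(2-{[(5E,9E)-6,10,14-trimethyl-2-methylidenepentadeca-5,9,13-trien-1-yl]oxy}acetyl)oxazolidin-2-one | C=C(CC/C=C(\C)CC/C=C(\C)CCC=C(C)C)COCC(=O)N1[C@@H](Cc2ccccc2)COC1=O
F3 | step 4 | (S)-4-benzyl-3-[(R)-2-{[(5E,9E)-6,10,14-trimethyl-2-methylidenepentadeca-5,9,13-trien-1-yl]oxy}pent-4-enoyl]oxazolidin-2-one | C=CC[C@@H](OCC(=C)CC/C=C(\C)CC/C=C(\C)CCC=C(C)C)C(=O)N1[C@@H](Cc2ccccc2)COC1=O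
F4 | step 7 | (R)-5-[(3E,7E)-4,8,12-trimethyltrideca-3,7,11-trien-1-yl]-3,6-dihydro-2H-pyran-2-carbaldehyde | O=C[C@H]1CC=C(CC/C=C(\C)CC/C=C(\C)CCC=C(C)C)CO1
F5 | step 7 | (R)-2-ethynyl-5-[(3E,7E)-4,8,12-trimethyltrideca-3,7,11-trien-1-yl]-3,6-dihydro-2H-pyran | C#C[C@H]1CC=C(CC/C=C(\C)CC/C=C(\C)CCC=C(C)C)CO1
F6 | step 2 | ethyl (4E,8E)-2-acetyl-5,9,13-trimethyltetradeca-4,8,12-trienoate (racemic) | CCOC(=O)C(C(C)=O)C/C=C(\C)CC/C=C(\C)CCC=C(C)C
F7 | step 2 | (5E,9E)-6,10,14-trimethylpentadeca-5,9,13-trien-2-one | CC(=O)CC/C=C(\C)CC/C=C(\C)CCC=C(C)C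
F8 | step 2 | (5E,9E)-1-hydroxy-6,10,14-trimethylpentadeca-5,9,13-trien-2-one | OCC(=O)CC/C=C(\C)CC/C=C(\C)CCC=C(C)C
F9 | step 2 | ethyl 2-{[(5E,9E)-6,10,14-trimethyl-2-oxopentadeca-5,9,13-trien-1-yl]oxy}acetate | CCOC(=O)COCC(=O)CC/C=C(\C)CC/C=C(\C)CCC=C(C)C
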